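Late in the asked flask, you reckon the electrophile left by counting its half-lives while keeping in view the nucleophile still standing behind them.

- violet: electrophile 0.50 M; nucleophile 3 equiv; free base 0.80 equiv; run made earlier
- flask: electrophile 0.25 M; nucleophile 3.00 equiv; free base 0.800 equiv; time 2.0 min

- violet (time / s: electrophile / %, target / %): 10.0: 58.6, 39.4; 12.0: 53.1, 44.2

(each reading ± 0.5 percentage points)

- part of the electrophile that has reacted at 2.0 min
- share of the unused nucleophile that is free and not bound as protonated nucleophile, at 2.0 min

- the earlier runs do not show how much of nucleophile is bound; that part of a forecast is a guess
- no earlier run changes the charge of free base; that part of a forecast is a guess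

My own reckoning starts from the later violet reading. With the nucleophile held at its charge, that reading gives you a rate constant of 0.0352 /M/s. Take the main step first, as a pseudo-first-order decay in the asked flask: the half-life of the electrophile at the charged nucleophile is 0.438 min. Then 2.0 min holds 4.57 half-lives, which gives 95.8% reacted.

Now add the spending of nucleophile, one for each electrophile, and the integrated rate law lowers this to 91.6%.

Last, add the acid. I assume each reacted electrophile sets one free, and the free base takes the first 0.800 equiv. I let the excess, 0.0289 M, bind nucleophile, and that is small beside the 0.521 M unused. So I keep 91.6% and reckon the free share at 94.4%.

The forecast gives 92% and 90%; its own reckoning of the free share stood at about 94%, and it then guessed lower: “Earlier proton sharing with the base would lower this”.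

The flask gives 92.9% and 91.1%, so the forecast held on both. Its electrophile left is 7.1%, against 4.21% from the half-life count. Free base is still 21% of its charge at 2.0 min, beside 0.0453 M of protonated nucleophile, more than my 0.0289 M.

    nucleophile + target → over-reaction product (k = 0.00250 /M/s)
    electrophile + acid set free ⇌ idle adduct, settled at all times (K = 2.90 /M)
    acid set free + free base ⇌ salt of the base (K = 16000 /M, k = 1.90 /M/s)
    electrophile + acid set free → side product (k = 0.190 /M/s)
    nucleophile + acid set free ⇌ protonated nucleophile, settled at all times (K = 15.0 /M)
    electrophile + nucleophile → acid set free + target (k = 0.0400 /M/s)

In the neighbour charged with 0.750 equiv of nucleophile, the half-life reckoned at the charged nucleophile stretches to 1.75 min, so 2.0 min holds 1.14 of them. Nucleophile is the limiting reagent there, and spending it one for one gives 41.0% reacted. That neighbour shows 46.4% reacted, with 41.0% as target and 4.24% as side product.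

The readings are simulated for an exercise, and the scatter is random.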